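the same everywhere: starting material 0.25 M; capture agent 0.0125 M
- alder: free catalyst 3.2 mM; run made earlier
- oak: free catalyst 3.7 mM; run made earlier
- birch: free catalyst 4.7 mM; run made earlier
- eta: free catalyst 2.5 mM; time 2.5 min
- delta: free catalyst 6.2 mM; time 2.5 min

| run | time / min | catalyst intermediate A / % | starting material / % | trapped intermediate / % | target / % |
|---|---|---|---|---|---|
| alder | 0.500 | 0 | 81.5 | 0.1 | 20.5 |
| alder | 1.00 | 0 | 73.5 | 0.5 | 28.0 |
| alder | 1.50 | 0 | 69.3 | 1.5 | 27.5 |
| alder | 2.00 | 0.8 | 66.5 | 2.0 | 29.5 |
| alder | 2.50 | 0 | 67.5 | 0 | 32.9 |
| oak | 0.200 | 1.7 | 87.6 | 0 | 13.2 |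
| oak | 0.417 | 0.4 | 80.7 | 1.5 | 18.2 |
| oak | 0.667 | 1.6 | 71.4 | 1.8 | 23.9 |
| oak | 1.33 | 0 | 65.9 | 1.9 | 33.3 |
| oak | 2.50 | 0 | 61.4 | 1.8 | 36.3 |
| birch | 0.200 | 0.2 | 85.7 | 0 | 14.8 |
| birch | 0.417 | 0 | 71.9 | 0.1 | 25.3 |
| birch | 0.667 | 0 | 69.9 | 0 | 31.3 |
| birch | 1.33 | 0.6 | 53.5 | 1.9 | 42.8 |
| birch | 2.50 | 0 | 49.1 | 1.3 | 49.3 |

(standard deviation of a reading: 1 percentage point)

- which of these there is most of at the end, counted by the starting material in it, eta (target / trapped intermediate / starting material / catalyst intermediate A)
- which of these there is most of at the end, counted by the starting material in it, delta (target / trapped intermediate / starting material / catalyst intermediate A)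
- the largest of these amounts at the end, in percent of the starting material charged, eta
- the largest of these amounts at the end, in percent of the starting material charged, delta

- Take birch, the run richest in catalyst: its end target stands at 49.3 %, against 32.9 % in alder, from the same starting material charge. Read that as a dying catalyst, not an equilibrium.
- Let each catalyst lost take one capture agent, in competition with turnover. Target per catalyst lost (the running turnover number) then goes as K/[capture agent], and the end state is [target] = K ln([capture agent]₀/([capture agent]₀ − [catalyst]₀)).
- Solve for K: alder gives 278 mM, oak 259 mM and birch 261 mM. Keep their mean as K, the trap constant, the [capture agent] at which a catalyst makes one target per loss: 266 mM.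
- Object: trapped intermediate reads 1.3 % in birch with a scatter of 1 percentage point, so those readings can't prove one-for-one. Object further: a plain count of target per catalyst charged, with no fall in [capture agent], reads 25.7 in alder, 24.5 in oak and 26.2 in birch, so these runs can't separate it from the logarithm.
- Compute the ceilings: target 23.7 % for eta and 72.9 % for delta. The plain count gives delta 63.2 %, so the two rules part there; carry the logarithm as an assumption, not a finding.
- Object again: a ceiling is an end state, and the flask is read at 2.5 min. Birch reaches half of its end target by 0.417 min; take that as the catalyst half-life near the charge, and assume it stretches as [starting material][capture agent] fall.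
- Midway to its ceiling, delta's half-life is then 0.873 min, which leaves 13.7 % of its catalyst alive at 2.5 min. My delta target is therefore 59.4 %.
- The same clock gives eta 0.526 min, so 3.71 % of its catalyst lives on. Hold eta at its ceiling, with starting material near 76.3 %.
- The forecast says starting material at 76 % (72 % to 80 %) for eta and target at 69 % (61 % to 76 %) for delta, above my delta figure, holding that “the capture agent kills catalyst one-for-one, in competition with turnover”.
- The flasks give starting material at 74.9 % in eta and target at 64.4 % in delta.

    catalyst intermediate B → spent catalyst (k = 0.00990 s⁻¹)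
    starting material + free catalyst → catalyst intermediate A (k = 4.50 L mol⁻¹ s⁻¹)
    catalyst intermediate B → free catalyst + target (k = 23.0 s⁻¹)
    catalyst intermediate A ⇌ catalyst intermediate B (K = 10.0, k = 6.90 s⁻¹)
    capture agent + catalyst intermediate B → trapped intermediate (k = 83.0 L mol⁻¹ s⁻¹)

- At 2.50 min in delta, catalyst intermediate B has a half-life of 0.030 s by turnover against 1.2 s by capture, a ratio of 40.0. K over the capture agent left there, 56 % of its charge, gives 38.0 target per catalyst lost, and with free catalyst at 9.38 % of the catalyst charged, delta's starting material still falls from 33.4 % to 23.0 % by 25.0 min.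
- Now take a neighbour flask, delta's charge read at 1.0 min, with 64 % of the capture agent left: K gives target 47.5 %. The computed flask holds 49.4 %.

The runs come from a simulation on assumed constants; noise was put on by code.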